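**Strategy.** The most crowded ether, B4–O–C1, is not made bimolecularly. Ring B has a hydroxyl at B3 next to B4, and ring C has a hydrogen at C6 next to C1. A carboxyl carbon placed on C6 and esterified to the B3 oxygen therefore ties the two rings together. The precursor is this depside: a ring C–D–E salicylic acid with a free C1 hydroxyl, bound to the ring A–B bromophenol with bromine on B4. Copper-mediated O-arylation closes the seven-membered depsidone ring and forms B4–O in one operation. Saponification returns the B3 hydroxyl, the carboxyl leaves C6 as CO2, and BBr3 removes the twelve methyl ethers.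

Key step: step 13

Labels: rings A–E run from the 2,4,6-trihydroxyphenoxy end to the 3,4,5-trihydroxyphenoxy end.
- Ring B: B1 bears the oxygen to ring A, B4 the oxygen to ring C, and B3 and B5 bear hydroxyls.
- Ring C: C1 bears the oxygen to ring B, C2 the oxygen to ring D, C3–C5 bear hydroxyls, and C6 bears hydrogen.
- Ring D: D1 bears the oxygen to ring C and D5 the oxygen to ring E.

Structure check: twelve methoxy groups plus the ester oxygen account for the thirteen hydroxyls of the target.

Design remark: the B4 bromine and the single unmethylated B3 oxygen are bought in place. Bromination or mono-demethylation after ring A is attached would have to choose among several equally activated C–H sites and five similar methoxy groups.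

Assumption: the five starting materials are taken as catalogue chemicals.

**Step 1**
Reactants: 1 2-bromo-3-methoxyphenol
Product: 2 2-bromo-1-methoxy-3-(methoxymethoxy)benzene
Conditions: NaH, MOMCl, THF/DMF, 0 °C to rt
Reagents that add atoms: chloromethyl methyl ether, COCCl
Why: Williamson-type O-alkylation of the sodium phenoxide masks the future B3 ester oxygen as an acetal that tolerates iridium, copper and base.

**Step 2**
Reactants: 2 2-bromo-1-methoxy-3-(methoxymethoxy)benzene
Product: 4 2-bromo-5-iodo-1-methoxy-3-(methoxymethoxy)benzene, via pinacol boronate 3 (not isolated)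
Conditions: [Ir(OMe)(cod)]2 (1.5 mol %), dtbpy (3 mol %), B2pin2, THF, 80 °C; volatiles off; then CuI (10 mol %), 1,10-phenanthroline (20 mol %), KI, MeOH/H2O, air, 80 °C
Reagents that add atoms: potassium iodide, [K+].[I-] (iodine of 4); bis(pinacolato)diboron, CC1(C)OB(OC1(C)C)B1OC(C)(C)C(C)(C)O1 (boryl group of intermediate 3 only)
Why: Sterically governed iridium-catalysed C–H borylation of a 1,2,3-trisubstituted arene takes the only C–H without an ortho neighbour (future B1) and spares C–Br, and the known copper-catalysed aerobic iododeboronation then puts iodine on that same carbon.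

**Step 3**
Reactants: 4 2-bromo-5-iodo-1-methoxy-3-(methoxymethoxy)benzene; 5 2,4,6-trimethoxyphenol
Product: 6 2-bromo-1-methoxy-3-(methoxymethoxy)-5-(2,4,6-trimethoxyphenoxy)benzene
Conditions: CuI (10 mol %), picolinic acid (20 mol %), K3PO4, DMSO, 80 °C, Ar
Reagents that add atoms: none
Why: Ligand-accelerated Ullmann diaryl ether coupling in which the open C–I bond should react far faster than the C–Br bond shielded by two ortho alkoxy groups, while the inert atmosphere protects the easily oxidised phenol 5.

**Step 4**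
Reactants: 6 2-bromo-1-methoxy-3-(methoxymethoxy)-5-(2,4,6-trimethoxyphenoxy)benzene
Product: 7 2-bromo-3-methoxy-5-(2,4,6-trimethoxyphenoxy)phenol (ring A–B bromophenol)
Conditions: HCl (cat.), MeOH, 45 °C
Reagents that add atoms: none
Why: Acid-catalysed acetal exchange (MOM cleavage) in methanol traps the formaldehyde unit as dimethoxymethane and leaves the methyl ethers, the diaryl ether and the bromide alone.

**Step 5**
Reactants: 8 3-bromo-4,5-dimethoxybenzaldehyde; 9 3,4,5-trimethoxyphenol
Product: 10 3,4-dimethoxy-5-(3,4,5-trimethoxyphenoxy)benzaldehyde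
Conditions: CuI (20 mol %), N,N-dimethylglycine (40 mol %), Cs2CO3, 1,4-dioxane, 100 °C, Ar
Reagents that add atoms: none
Why: Ullmann diaryl ether coupling of a phenol without ortho substituents with a bromide that has only one, using a tertiary amino acid ligand that cannot condense with the aldehyde.

**Step 6**
Reactants: 10 3,4-dimethoxy-5-(3,4,5-trimethoxyphenoxy)benzaldehyde
Product: 12 3,4-dimethoxy-5-(3,4,5-trimethoxyphenoxy)phenol (ring D–E phenol), via aryl formate 11 (not isolated)
Conditions: mCPBA, CH2Cl2, 0 °C to rt; aq. NaHCO3 wash; then K2CO3 (cat.), MeOH, rt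
Reagents that add atoms: 3-chloroperoxybenzoic acid, OOC(=O)c1cccc(Cl)c1
Why: Baeyer–Villiger oxidation with a Dakin-type outcome, since the aryl group with its para methoxy group migrates in the Criegee adduct and the reactive aryl formate is methanolysed directly.

**Step 7**
Reactants: 13 3,4,5-trimethoxybenzaldehyde
Product: 14 2-bromo-3,4,5-trimethoxybenzaldehyde
Conditions: NBS, CHCl3, reflux
Reagents that add atoms: N-bromosuccinimide, O=C1CCC(=O)N1Br
Why: Electrophilic aromatic bromination at one of two equivalent free positions, after which bromine and formyl together deactivate the ring against a second substitution.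

**Step 8**
Reactants: 14 2-bromo-3,4,5-trimethoxybenzaldehyde; 12 3,4-dimethoxy-5-(3,4,5-trimethoxyphenoxy)phenol
Product: 15 2-[3,4-dimethoxy-5-(3,4,5-trimethoxyphenoxy)phenoxy]-3,4,5-trimethoxybenzaldehyde
Conditions: CuI (20 mol %), N,N-dimethylglycine (40 mol %), Cs2CO3, 1,4-dioxane, 105 °C, Ar
Reagents that add atoms: none
Why: Ullmann diaryl ether coupling in which the ortho formyl group activates the hindered C–Br bond by electron withdrawal and by binding copper, and the phenol 12 has two free ortho positions.

**Step 9**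
Reactants: 15 2-[3,4-dimethoxy-5-(3,4,5-trimethoxyphenoxy)phenoxy]-3,4,5-trimethoxybenzaldehyde
Product: 17 2-[3,4-dimethoxy-5-(3,4,5-trimethoxyphenoxy)phenoxy]-3,4,5-trimethoxyphenol (ring C–D–E phenol), via aryl formate 16 (not isolated)
Conditions: mCPBA, CH2Cl2, 0 °C to rt; aq. NaHCO3 wash; then K2CO3 (cat.), MeOH, rt
Reagents that add atoms: 3-chloroperoxybenzoic acid, OOC(=O)c1cccc(Cl)c1
Why: Baeyer–Villiger oxidation in which the ortho aryloxy and para methoxy groups ensure aryl migration, turning the formyl carbon site into the C1 hydroxyl after methanolysis of the formate.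

**Step 10**
Reactants: 17 2-[3,4-dimethoxy-5-(3,4,5-trimethoxyphenoxy)phenoxy]-3,4,5-trimethoxyphenol
Product: 18 3-[3,4-dimethoxy-5-(3,4,5-trimethoxyphenoxy)phenoxy]-2-hydroxy-4,5,6-trimethoxybenzaldehyde
Conditions: MgCl2, Et3N, (CH2O)n, MeCN, reflux; then 1 M HCl
Reagents that add atoms: paraformaldehyde, counted as formaldehyde, C=O
Why: Magnesium-mediated ortho-formylation (Casnati–Skattebøl reaction) delivers formaldehyde within the magnesium phenoxide to the only free ortho carbon C6, so rings D and E, which hold no free hydroxyl, stay untouched.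

**Step 11**
Reactants: 18 3-[3,4-dimethoxy-5-(3,4,5-trimethoxyphenoxy)phenoxy]-2-hydroxy-4,5,6-trimethoxybenzaldehyde
Product: 19 3-[3,4-dimethoxy-5-(3,4,5-trimethoxyphenoxy)phenoxy]-2-hydroxy-4,5,6-trimethoxybenzoic acid (ring C salicylic acid)
Conditions: NaClO2, NaH2PO4, 2-methyl-2-butene (large excess), t-BuOH/THF/H2O, 0 °C to rt; used without delay
Reagents that add atoms: sodium chlorite, [Na+].[O-]Cl=O
Why: Pinnick oxidation at buffered pH converts the aldehyde selectively, the alkene intercepts hypochlorous acid before it can chlorinate rings D and E, and the mild acidity avoids early loss of CO2.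

**Step 12**
Reactants: 19 ring C salicylic acid; 7 2-bromo-3-methoxy-5-(2,4,6-trimethoxyphenoxy)phenol
Product: 20 depside, 2-bromo-3-methoxy-5-(2,4,6-trimethoxyphenoxy)phenyl 3-[3,4-dimethoxy-5-(3,4,5-trimethoxyphenoxy)phenoxy]-2-hydroxy-4,5,6-trimethoxybenzoate
Conditions: DCC, DMAP (cat.), CH2Cl2, 0 °C to rt
Reagents that add atoms: none
Why: Steglich-type carbodiimide esterification, the usual way to depsides from free salicylic acids, works here because the C1 hydroxyl is hydrogen-bonded and flanked on both sides and so does not compete, and the neutral medium does not trigger decarboxylation.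

**Step 13**
Reactants: 20 depside
Product: 21 depsidone, the dibenzo[b,e][1,4]dioxepin-11-one in which rings B and C are joined by the new B4–O–C1 ether and by the lactone C6–C(=O)–O–B3
Conditions: CuI (0.5 equiv), 1,10-phenanthroline (1 equiv), Cs2CO3 (2 equiv), 4 Å MS, 1,4-dioxane, slow addition of 20 to about 5 mM, 100 °C, Ar
Reagents that add atoms: none
Why: Cs2CO3 deprotonates the only free hydroxyl (C1–OH), the phenoxide binds ligated monovalent copper, oxidative addition of the nearby B4–Br bond gives an eight-membered metallacycle of trivalent copper, and reductive elimination forms the B4–O bond. The closest known reaction type is the intramolecular Ullmann diaryl ether synthesis, a known way to close depsidone rings from 2-halophenyl salicylates. The one new ring is seven-membered (carbonyl carbon, ester oxygen, B3, B4, ether oxygen, C1, C6) and closes in a formal 7-exo sense, the departing bromide lying outside the ring. No stereocenter is formed. The step needs ring closure to win over bimolecular coupling and over intermolecular acyl transfer, and this is secured by the ester holding the C1 oxygen within reach of B4, by the presence of one halide and one free hydroxyl only, and by high dilution. A dry, non-nucleophilic medium protects the aryl ester, the electron-rich ring B rules out a Smiles-type ipso attack at B3, and any lactone opened after closure merely anticipates the next step.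

**Step 14**
Reactants: 21 depsidone
Product: 23 3-methoxy-2-{2-[3,4-dimethoxy-5-(3,4,5-trimethoxyphenoxy)phenoxy]-3,4,5-trimethoxyphenoxy}-5-(2,4,6-trimethoxyphenoxy)phenol (pentamer dodecamethyl ether, free B3 hydroxyl), via ring-opened acid 22 (not isolated)
Conditions: KOH, 1,4-dioxane/H2O, 60 °C; then 6 M HCl to pH < 1, 90 °C
Reagents that add atoms: potassium hydroxide, [K+].[OH-] (its oxygen enters intermediate 22 only and leaves again in CO2; 23 gains hydrogen only)
Why: Saponification of the aryl ester lactone is followed by acid-catalysed protodecarboxylation, in which ipso protonation at C6 is favoured by two ortho oxygens and one para oxygen and by relief of strain in the hexasubstituted ring.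

**Step 15**
Reactants: 23 pentamer dodecamethyl ether
Product: 24 target CNP0154768.0
Conditions: BBr3 (about 25 equiv), CH2Cl2, −78 °C to rt, Ar; then degassed H2O, 0 °C; reversed-phase purification under Ar
Reagents that add atoms: none
Why: Lewis acid ether cleavage with BBr3, in which bromide attacks only the sp3 methyl carbons of the boron-complexed ethers, so the four diaryl ether bonds remain.

**Compound list**
1 | 2-bromo-3-methoxyphenol | COc1cccc(O)c1Br | starting material
2 | 2-bromo-1-methoxy-3-(methoxymethoxy)benzene | COCOc1cccc(OC)c1Br | intermediate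
3 | 2-[4-bromo-3-methoxy-5-(methoxymethoxy)phenyl]-4,4,5,5-tetramethyl-1,3,2-dioxaborolane | COCOc1cc(B2OC(C)(C)C(C)(C)O2)cc(OC)c1Br | intermediate
4 | 2-bromo-5-iodo-1-methoxy-3-(methoxymethoxy)benzene | COCOc1cc(I)cc(OC)c1Br | intermediate
5 | 2,4,6-trimethoxyphenol | COc1cc(OC)c(O)c(OC)c1 | starting material
6 | 2-bromo-1-methoxy-3-(methoxymethoxy)-5-(2,4,6-trimethoxyphenoxy)benzene | COCOc1cc(Oc2c(OC)cc(OC)cc2OC)cc(OC)c1Br | intermediate
7 | 2-bromo-3-methoxy-5-(2,4,6-trimethoxyphenoxy)phenol | Oc1cc(Oc2c(OC)cc(OC)cc2OC)cc(OC)c1Br | intermediate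
8 | 3-bromo-4,5-dimethoxybenzaldehyde | COc1cc(C=O)cc(Br)c1OC | starting material
9 | 3,4,5-trimethoxyphenol | COc1cc(O)cc(OC)c1OC | starting material
10 | 3,4-dimethoxy-5-(3,4,5-trimethoxyphenoxy)benzaldehyde | COc1cc(C=O)cc(Oc2cc(OC)c(OC)c(OC)c2)c1OC | intermediate
11 | 3,4-dimethoxy-5-(3,4,5-trimethoxyphenoxy)phenyl formate | COc1cc(OC=O)cc(Oc2cc(OC)c(OC)c(OC)c2)c1OC | intermediate
12 | 3,4-dimethoxy-5-(3,4,5-trimethoxyphenoxy)phenol | COc1cc(O)cc(Oc2cc(OC)c(OC)c(OC)c2)c1OC | intermediate
13 | 3,4,5-trimethoxybenzaldehyde | COc1cc(C=O)cc(OC)c1OC | starting material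
14 | 2-bromo-3,4,5-trimethoxybenzaldehyde | COc1cc(C=O)c(Br)c(OC)c1OC | intermediate
15 | 2-[3,4-dimethoxy-5-(3,4,5-trimethoxyphenoxy)phenoxy]-3,4,5-trimethoxybenzaldehyde | O=Cc1cc(OC)c(OC)c(OC)c1Oc1cc(OC)c(OC)c(Oc2cc(OC)c(OC)c(OC)c2)c1 | intermediate
16 | 2-[3,4-dimethoxy-5-(3,4,5-trimethoxyphenoxy)phenoxy]-3,4,5-trimethoxyphenyl formate | O=COc1cc(OC)c(OC)c(OC)c1Oc1cc(OC)c(OC)c(Oc2cc(OC)c(OC)c(OC)c2)c1 | intermediate
17 | 2-[3,4-dimethoxy-5-(3,4,5-trimethoxyphenoxy)phenoxy]-3,4,5-trimethoxyphenol | Oc1cc(OC)c(OC)c(OC)c1Oc1cc(OC)c(OC)c(Oc2cc(OC)c(OC)c(OC)c2)c1 | intermediate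
18 | 3-[3,4-dimethoxy-5-(3,4,5-trimethoxyphenoxy)phenoxy]-2-hydroxy-4,5,6-trimethoxybenzaldehyde | Oc1c(C=O)c(OC)c(OC)c(OC)c1Oc1cc(OC)c(OC)c(Oc2cc(OC)c(OC)c(OC)c2)c1 | intermediate
19 | 3-[3,4-dimethoxy-5-(3,4,5-trimethoxyphenoxy)phenoxy]-2-hydroxy-4,5,6-trimethoxybenzoic acid | Oc1c(C(=O)O)c(OC)c(OC)c(OC)c1Oc1cc(OC)c(OC)c(Oc2cc(OC)c(OC)c(OC)c2)c1 | intermediate
20 | depside: 2-bromo-3-methoxy-5-(2,4,6-trimethoxyphenoxy)phenyl ester of 19 | Oc1c(C(=O)Oc2cc(Oc3c(OC)cc(OC)cc3OC)cc(OC)c2Br)c(OC)c(OC)c(OC)c1Oc4cc(OC)c(OC)c(Oc5cc(OC)c(OC)c(OC)c5)c4 | intermediate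
21 | depsidone: pentamer skeleton with rings B and C also bridged by the lactone carbonyl from C6 to the B3 oxygen | O=C1Oc2cc(Oc3c(OC)cc(OC)cc3OC)cc(OC)c2Oc6c1c(OC)c(OC)c(OC)c6Oc4cc(OC)c(OC)c(Oc5cc(OC)c(OC)c(OC)c5)c4 | intermediate
22 | 2-[2-hydroxy-6-methoxy-4-(2,4,6-trimethoxyphenoxy)phenoxy]-3-[3,4-dimethoxy-5-(3,4,5-trimethoxyphenoxy)phenoxy]-4,5,6-trimethoxybenzoic acid | OC(=O)c1c(OC)c(OC)c(OC)c(Oc2cc(OC)c(OC)c(Oc3cc(OC)c(OC)c(OC)c3)c2)c1Oc1c(O)cc(Oc2c(OC)cc(OC)cc2OC)cc1OC | intermediate
23 | pentamer dodecamethyl ether with free B3 hydroxyl | COc1cc(Oc2c(O)cc(Oc3c(OC)cc(OC)cc3OC)cc2OC)c(Oc2cc(OC)c(OC)c(Oc3cc(OC)c(OC)c(OC)c3)c2)c(OC)c1OC | intermediate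
24 | CNP0154768.0: 2,4,6-trihydroxyphenyl (A)–O–3,5-dihydroxy-1,4-phenylene (B)–O–3,4,5-trihydroxy-1,2-phenylene (C)–O–4,5-dihydroxy-1,3-phenylene (D)–O–3,4,5-trihydroxyphenyl (E) | Oc1cc(O)c(Oc2cc(O)c(Oc3cc(O)c(O)c(O)c3Oc3cc(O)c(O)c(Oc4cc(O)c(O)c(O)c4)c3)c(O)c2)c(O)c1 | target

**Step count**
- Total steps: 15.
- Longest linear sequence: 10 steps (5, 6, 8, 9, 10, 11, 12, 13, 14, 15), starting from 8 and 9.

**Steps most likely to fail**

1. **Step 13.**
   - Risk: oxidative addition at the electron-rich, doubly ortho-substituted B4–Br bond may be slower than hydrolysis or intermolecular transfer of the aryl ester by the caesium phenoxide. Hydrodebromination may also compete.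
   - Fallback (untethered coupling): it sets out from phenol 17 and the protected bromide 6. These are joined in a bimolecular Ullmann ether coupling (stoichiometric CuI, picolinic acid, K3PO4, DMSO, 120 °C, excess of 6).
   - Why it may work: no ester is present, so forcing conditions are tolerable, and 17 carries only one ortho substituent.
   - Return: the coupling should give the MOM-protected pentamer ether F1. HCl in MeOH removes the acetal, and the route is rejoined at 23.

2. **Step 12.**
   - Risk: acylation of the hindered, weakly nucleophilic bromophenol may be slow. The activated acid could then rearrange to the N-acylurea, acylate another molecule at its C1 hydroxyl, or lose CO2 on standing.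
   - Fallback (masked C1 hydroxyl, stronger activation): it sets out from aldehyde 18. MOMCl with i-Pr2NEt should give the MOM-protected aldehyde F2, and Pinnick oxidation the MOM-protected acid F3.
   - Coupling: F3 has no free phenol and can be activated strongly with 2-methyl-6-nitrobenzoic anhydride, DMAP and Et3N (Shiina esterification). Coupling with 7 should give the MOM-protected depside F4.
   - Return: HCl in MeOH/CH2Cl2 at 0 °C frees the C1 hydroxyl without touching the hindered ester, and the route is rejoined at 20.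

3. **Step 15.**
   - Risk: twelvefold cleavage may stall when partly demethylated boron complexes precipitate. The free polyphenol may also oxidise in air during isolation.
   - Fallback (derivatise, purify, release): it sets out from 23. After the BBr3 treatment the crude polyphenol is not purified but acetylated at once (Ac2O, pyridine, Ar) to the tridecaacetate F5.
   - Why it may work: F5 is stable and can be separated from under-cleaved material on ordinary silica gel.
   - Return: acid-catalysed methanolysis (HCl in dry MeOH, Ar), which avoids oxidisable phenolates, comes back to the route at 24.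

**Further compounds**
F1 | step 13 | MOM-protected pentamer ether (23 with B3–OCH2OCH3) | COCOc1cc(Oc2c(OC)cc(OC)cc2OC)cc(OC)c1Oc1cc(OC)c(OC)c(OC)c1Oc1cc(OC)c(OC)c(Oc2cc(OC)c(OC)c(OC)c2)c1
F2 | step 12 | MOM-protected aldehyde, 3-[3,4-dimethoxy-5-(3,4,5-trimethoxyphenoxy)phenoxy]-4,5,6-trimethoxy-2-(methoxymethoxy)benzaldehyde | COCOc1c(C=O)c(OC)c(OC)c(OC)c1Oc1cc(OC)c(OC)c(Oc2cc(OC)c(OC)c(OC)c2)c1
F3 | step 12 | MOM-protected acid, 3-[3,4-dimethoxy-5-(3,4,5-trimethoxyphenoxy)phenoxy]-4,5,6-trimethoxy-2-(methoxymethoxy)benzoic acid | COCOc1c(C(=O)O)c(OC)c(OC)c(OC)c1Oc1cc(OC)c(OC)c(Oc2cc(OC)c(OC)c(OC)c2)c1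
F4 | step 12 | MOM-protected depside (20 with C1–OCH2OCH3) | COCOc1c(C(=O)Oc2cc(Oc3c(OC)cc(OC)cc3OC)cc(OC)c2Br)c(OC)c(OC)c(OC)c1Oc1cc(OC)c(OC)c(Oc2cc(OC)c(OC)c(OC)c2)c1
F5 | step 15 | tridecaacetate of 24 | CC(=O)Oc1cc(OC(C)=O)c(Oc2cc(OC(C)=O)c(Oc3cc(OC(C)=O)c(OC(C)=O)c(OC(C)=O)c3Oc3cc(OC(C)=O)c(OC(C)=O)c(Oc4cc(OC(C)=O)c(OC(C)=O)c(OC(C)=O)c4)c3)c(OC(C)=O)c2)c(OC(C)=O)c1
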